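**Retrosynthetic overview**
- Feature: in ring C, C3 is a single oxygen-bearing carbon. It sits between C4 (the ketone carbon on ring A) and C2 (bonded to O1 and ring B), and both neighbours are at the carboxylic acid oxidation level.
- C3 is therefore removed as an alkoxymethylene phosphorane. C3–C4 comes from C-acylation by a ring-A acid chloride. C2=C3 comes from an intramolecular Wittig reaction on the ring-B aryl ester that already holds O1–C2.
- The acid chloride traces back through the acid, the O-aroylated salicylaldehyde and an ortho-formylation to 3,4,5-tris(benzyloxy)phenol, which is made from the benzaldehyde by a Baeyer–Villiger/Dakin-type oxidation.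
- O3 arrives as a 2-(trimethylsilyl)ethyl ether, orthogonal to the four benzyl ethers. Fluoride frees O3 alone, and O3 is sulfated before hydrogenolysis and the final proton exchange.
- Ring order: rings A and B are bought as arenes, and ring C is the only ring made.

Key step: step 6

Assumption: the free hydrogen sulfate drawn is the goal, so the more stable sodium salt is carried as far as possible and protonated last. The molecule has no stereocentre, so no step has to set configuration.

**Step 1**
Reactants: 1 3,4,5-tris(benzyloxy)benzaldehyde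
Product: 3 3,4,5-tris(benzyloxy)phenol, via aryl formate 2 (not isolated)
Conditions: mCPBA, CH2Cl2, 0 °C → rt; aq. NaHCO3 wash; then K2CO3 (cat.), MeOH/THF, rt, Ar
Reagents that add atoms: mCPBA (3-chloroperoxybenzoic acid), O=C(OO)c1cccc(Cl)c1
Why: Baeyer–Villiger oxidation in its Dakin-type sense, chosen because the aldehyde has no free hydroxyl for the alkaline H2O2 variant: the electron-rich aryl group, pushed by the para benzyloxy oxygen, migrates to oxygen in the peracid adduct in preference to hydride, and the formate is then transesterified by methanol under catalytic base without harm to the benzyl ethers.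

**Step 2**
Reactants: 3 3,4,5-tris(benzyloxy)phenol
Product: 4 4,5,6-tris(benzyloxy)-2-hydroxybenzaldehyde
Conditions: MgCl2, Et3N, (CH2O)n, THF, reflux; 1 M HCl work-up
Reagents that add atoms: paraformaldehyde (as formaldehyde), C=O
Why: Casnati–Skattebøl ortho-formylation, in which magnesium holds the phenoxide oxygen and formaldehyde together so that the new C–C bond can form only at one of the two equivalent ortho positions, and a second formaldehyde accepts hydride to raise the hydroxymethyl stage to the aldehyde.

**Step 3**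
Reactants: 4 4,5,6-tris(benzyloxy)-2-hydroxybenzaldehyde; 5 4-(benzyloxy)benzoyl chloride
Product: 6 3,4,5-tris(benzyloxy)-2-formylphenyl 4-(benzyloxy)benzoate
Conditions: Et3N, DMAP (cat.), CH2Cl2, 0 °C → rt
Reagents that add atoms: none
Why: O-acylation of a phenol under nucleophilic catalysis by DMAP, whose acylpyridinium ion is reactive enough to overcome the hydrogen bond between the phenol and the formyl group, so that the O1–C2 bond and ring B are installed in one operation.

**Step 4**
Reactants: 6 3,4,5-tris(benzyloxy)-2-formylphenyl 4-(benzyloxy)benzoate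
Product: 7 4,5,6-tris(benzyloxy)-2-{[4-(benzyloxy)benzoyl]oxy}benzoic acid
Conditions: NaClO2, NaH2PO4, 2-methyl-2-butene, t-BuOH/THF/H2O, 0 °C → rt
Reagents that add atoms: NaClO2 (sodium chlorite), [Na+].[O-]Cl=O
Why: Pinnick oxidation, in which chlorous acid in a weakly acidic buffer oxidises even hindered aryl aldehydes while sparing the aryl ester and the benzyl ethers, and the alkene traps HOCl before it can chlorinate the one free C–H position of the electron-rich ring.

**Step 5**
Reactants: 7 4,5,6-tris(benzyloxy)-2-{[4-(benzyloxy)benzoyl]oxy}benzoic acid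
Product: 8 4,5,6-tris(benzyloxy)-2-{[4-(benzyloxy)benzoyl]oxy}benzoyl chloride
Conditions: (COCl)2, DMF (cat.), CH2Cl2, 0 °C → rt; evaporate, use crude
Reagents that add atoms: oxalyl chloride, O=C(Cl)C(=O)Cl
Why: Acid chloride formation through the Vilsmeier-type chloroiminium ion, a mild method with gaseous by-products only that is routine for O-acylsalicylic acids and leaves the neighbouring aryl ester in place.

**Step 6**
Reactants: 8 4,5,6-tris(benzyloxy)-2-{[4-(benzyloxy)benzoyl]oxy}benzoyl chloride; 9 [2-(trimethylsilyl)ethoxymethyl]triphenylphosphonium chloride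
Product: 13 5,6,7-tris(benzyloxy)-2-[4-(benzyloxy)phenyl]-3-[2-(trimethylsilyl)ethoxy]-4H-chromen-4-one, via alkoxymethylene ylide 10 (not isolated), via acylphosphonium chloride 11 (not isolated), via keto ylide 12 (not isolated)
Conditions: 9 (2.05 equiv), NaN(SiMe3)2 (2.0 equiv), THF, −78 → 0 °C; 8 (1.0 equiv) in THF, −78 °C → rt; then solvent change to toluene, 110 °C
Reagents that add atoms: none
Why: Proposed new method: the non-stabilised, strongly nucleophilic carbon of ylide 10 should attack the acyl chloride of 8 to form the C3–C4 bond (salt 11), and the second equivalent of 10 should remove the now very acidic C3–H (transylidation) to give the α-alkoxy-β-keto ylide 12. On heating, C3 of 12 adds to the carbonyl carbon of the neighbouring 4-(benzyloxy)benzoate, phosphorus binds the former carbonyl oxygen and Ph3PO leaves, which creates the C2=C3 double bond. Ring C thus closes by a 6-(enolendo)-exo-trig attack of C3 on C2, a Wittig olefination that esters accept only when the ylide is tethered to them, and no stereocentre is formed. The closest known reaction type is the one-pot conversion of O-acylsalicylic acid derivatives with alkylidenephosphoranes into chromones and flavones through acyl ylides; a ylide bearing an alkoxy group on carbon has not been used there, and its oxygen lone pair should raise the nucleophilicity of 12 enough to offset the extra bulk at C3. The selectivity needed is acylation at the acid chloride and not at the aryl ester: the chloride is by far the better acylating group at −78 °C, the ester is deactivated by its para benzyloxy donor, and using just two equivalents of ylide leaves none free once 12 has formed.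

**Step 7**
Reactants: 13 5,6,7-tris(benzyloxy)-2-[4-(benzyloxy)phenyl]-3-[2-(trimethylsilyl)ethoxy]-4H-chromen-4-one
Product: 14 5,6,7-tris(benzyloxy)-2-[4-(benzyloxy)phenyl]-3-hydroxy-4H-chromen-4-one
Conditions: Bu4NF, THF, rt → 50 °C; 1 M HCl work-up
Reagents that add atoms: none
Why: Fluoride-induced β-elimination of a 2-(trimethylsilyl)ethyl ether, in which attack at silicon expels ethene and the stabilised chromon-3-olate, a leaving group comparable with a phenoxide, while benzyl ethers are inert to fluoride.

**Step 8**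
Reactants: 14 5,6,7-tris(benzyloxy)-2-[4-(benzyloxy)phenyl]-3-hydroxy-4H-chromen-4-one
Product: 16 sodium 5,6,7-tris(benzyloxy)-2-[4-(benzyloxy)phenyl]-4-oxo-4H-chromen-3-yl sulfate, via pyridinium sulfate 15 (not isolated)
Conditions: SO3·pyridine, pyridine, 50 °C; then aq. NaHCO3, 0 °C
Reagents that add atoms: sulfur trioxide–pyridine complex, O=S(=O)([O-])[n+]1ccccc1; NaHCO3, [Na+].OC([O-])=O
Why: O-sulfation with a sulfur trioxide–amine complex, where the 3-hydroxyl is the only free OH of 14 so the site is fixed by the protecting-group pattern, and bicarbonate exchange gives the stable sodium salt.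

**Step 9**
Reactants: 16 sodium 5,6,7-tris(benzyloxy)-2-[4-(benzyloxy)phenyl]-4-oxo-4H-chromen-3-yl sulfate
Product: 17 sodium 5,6,7-trihydroxy-2-(4-hydroxyphenyl)-4-oxo-4H-chromen-3-yl sulfate
Conditions: H2 (1 atm), 10% Pd/C, THF/MeOH/H2O, rt; filter under Ar
Reagents that add atoms: none
Why: Catalytic hydrogenolysis of aryl benzyl ethers under neutral conditions, which sulfate monoester salts and the conjugated C2=C3 bond of the chromone tolerate.

**Step 10**
Reactants: 17 sodium 5,6,7-trihydroxy-2-(4-hydroxyphenyl)-4-oxo-4H-chromen-3-yl sulfate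
Product: 18 5,6,7-trihydroxy-2-(4-hydroxyphenyl)-4-oxo-4H-chromen-3-yl hydrogen sulfate (target)
Conditions: polystyrene sulfonic acid resin (H+ form), H2O/MeOH, 0–5 °C, Ar; freeze-dry at once
Reagents that add atoms: none
Why: Cation exchange on a strongly acidic resin swaps Na+ for H+ without any excess of mineral acid, and cold handling with freeze-drying limits acid-catalysed solvolysis of the sulfate ester.

**Compound list**
1 | 3,4,5-tris(benzyloxy)benzaldehyde | O=Cc1cc(OCc2ccccc2)c(OCc2ccccc2)c(OCc2ccccc2)c1 | starting material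
2 | 3,4,5-tris(benzyloxy)phenyl formate | O=COc1cc(OCc2ccccc2)c(OCc2ccccc2)c(OCc2ccccc2)c1 | intermediate
3 | 3,4,5-tris(benzyloxy)phenol | Oc1cc(OCc2ccccc2)c(OCc2ccccc2)c(OCc2ccccc2)c1 | intermediate
4 | 4,5,6-tris(benzyloxy)-2-hydroxybenzaldehyde | O=Cc1c(O)cc(OCc2ccccc2)c(OCc2ccccc2)c1OCc1ccccc1 | intermediate
5 | 4-(benzyloxy)benzoyl chloride | O=C(Cl)c1ccc(OCc2ccccc2)cc1 | starting material
6 | 3,4,5-tris(benzyloxy)-2-formylphenyl 4-(benzyloxy)benzoate | O=Cc1c(OC(=O)c2ccc(OCc3ccccc3)cc2)cc(OCc2ccccc2)c(OCc2ccccc2)c1OCc1ccccc1 | intermediate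
7 | 4,5,6-tris(benzyloxy)-2-{[4-(benzyloxy)benzoyl]oxy}benzoic acid | O=C(O)c1c(OC(=O)c2ccc(OCc3ccccc3)cc2)cc(OCc2ccccc2)c(OCc2ccccc2)c1OCc1ccccc1 | intermediate
8 | 4,5,6-tris(benzyloxy)-2-{[4-(benzyloxy)benzoyl]oxy}benzoyl chloride | O=C(Cl)c1c(OC(=O)c2ccc(OCc3ccccc3)cc2)cc(OCc2ccccc2)c(OCc2ccccc2)c1OCc1ccccc1 | intermediate
9 | [2-(trimethylsilyl)ethoxymethyl]triphenylphosphonium chloride | C[Si](C)(C)CCOC[P+](c1ccccc1)(c1ccccc1)c1ccccc1.[Cl-] | starting material
10 | {[2-(trimethylsilyl)ethoxy]methylidene}triphenyl-λ5-phosphane | C[Si](C)(C)CCOC=P(c1ccccc1)(c1ccccc1)c1ccccc1 | intermediate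
11 | {2-[4,5,6-tris(benzyloxy)-2-{[4-(benzyloxy)benzoyl]oxy}phenyl]-2-oxo-1-[2-(trimethylsilyl)ethoxy]ethyl}triphenylphosphonium chloride (racemic at the phosphorus-bearing carbon) | C[Si](C)(C)CCOC(C(=O)c1c(OC(=O)c2ccc(OCc3ccccc3)cc2)cc(OCc2ccccc2)c(OCc2ccccc2)c1OCc1ccccc1)[P+](c1ccccc1)(c1ccccc1)c1ccccc1.[Cl-] | intermediate
12 | 3,4,5-tris(benzyloxy)-2-{[2-(trimethylsilyl)ethoxy](triphenyl-λ5-phosphanylidene)acetyl}phenyl 4-(benzyloxy)benzoate | C[Si](C)(C)CCOC(C(=O)c1c(OC(=O)c2ccc(OCc3ccccc3)cc2)cc(OCc2ccccc2)c(OCc2ccccc2)c1OCc1ccccc1)=P(c1ccccc1)(c1ccccc1)c1ccccc1 | intermediate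
13 | 5,6,7-tris(benzyloxy)-2-[4-(benzyloxy)phenyl]-3-[2-(trimethylsilyl)ethoxy]-4H-chromen-4-one | O=c1c(OCC[Si](C)(C)C)c(-c2ccc(OCc3ccccc3)cc2)oc2cc(OCc3ccccc3)c(OCc3ccccc3)c(OCc3ccccc3)c12 | intermediate
14 | 5,6,7-tris(benzyloxy)-2-[4-(benzyloxy)phenyl]-3-hydroxy-4H-chromen-4-one | O=c1c(O)c(-c2ccc(OCc3ccccc3)cc2)oc2cc(OCc3ccccc3)c(OCc3ccccc3)c(OCc3ccccc3)c12 | intermediate
15 | pyridinium 5,6,7-tris(benzyloxy)-2-[4-(benzyloxy)phenyl]-4-oxo-4H-chromen-3-yl sulfate | O=c1c(OS(=O)(=O)[O-])c(-c2ccc(OCc3ccccc3)cc2)oc2cc(OCc3ccccc3)c(OCc3ccccc3)c(OCc3ccccc3)c12.c1cc[nH+]cc1 | intermediate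
16 | sodium 5,6,7-tris(benzyloxy)-2-[4-(benzyloxy)phenyl]-4-oxo-4H-chromen-3-yl sulfate | O=c1c(OS(=O)(=O)[O-])c(-c2ccc(OCc3ccccc3)cc2)oc2cc(OCc3ccccc3)c(OCc3ccccc3)c(OCc3ccccc3)c12.[Na+] | intermediate
17 | sodium 5,6,7-trihydroxy-2-(4-hydroxyphenyl)-4-oxo-4H-chromen-3-yl sulfate | O=c1c(OS(=O)(=O)[O-])c(-c2ccc(O)cc2)oc2cc(O)c(O)c(O)c12.[Na+] | intermediate
18 | 5,6,7-trihydroxy-2-(4-hydroxyphenyl)-4-oxo-4H-chromen-3-yl hydrogen sulfate | O=c1c(OS(=O)(=O)O)c(-c2ccc(O)cc2)oc2cc(O)c(O)c(O)c12 | target

**Step count**
Total steps: 10. Longest linear sequence: 10 steps (1 → 18). Compounds 5 and 9 are bought and enter at steps 3 and 6.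

**Steps most likely to fail**

First, step 6.
- **Risk:** The bulky ylide may add only slowly to the doubly ortho-substituted, donor-rich acid chloride. It could then decay thermally or strip the aroyl group from the aryl ester instead. The closure may also stall, because a fully substituted C2=C3 bond has to form.
- **Fallback:** This uses known chemistry and puts the C3 oxygen in after ring closure instead of carrying it on the ylide. It sets out from 8.
  - Two equivalents of methylenetriphenylphosphorane (CH3PPh3Br, NaN(SiMe3)2, THF, −78 °C → rt) should give the parent acyl ylide 3,4,5-tris(benzyloxy)-2-[(triphenyl-λ5-phosphanylidene)acetyl]phenyl 4-(benzyloxy)benzoate F1.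
  - In refluxing toluene F1 undergoes the established intramolecular ester olefination to the flavone 5,6,7-tris(benzyloxy)-2-[4-(benzyloxy)phenyl]-4H-chromen-4-one F2.
  - Dimethyldioxirane (acetone/CH2Cl2, 0 °C) should epoxidise C2=C3 to the racemic 2,3-epoxyflavanone F3.
  - A trace of TsOH opens F3 with loss of the C3 proton to the flavonol.
- **Return:** The route is rejoined at 14, and step 7 is no longer needed.

Second, step 10.
- **Risk:** The product is itself a strong acid, so the sulfate ester may be solvolysed while the aqueous eluate is concentrated. The 5,6,7-trihydroxy ring A may also oxidise in air.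
- **Fallback:** This moves the proton exchange ahead of the deprotection, so that the target forms in a water-free medium. It sets out from 16.
  - 16 is treated in dry THF at 0 °C with one equivalent of HCl in dioxane. NaCl precipitates and is filtered off, leaving 5,6,7-tris(benzyloxy)-2-[4-(benzyloxy)phenyl]-4-oxo-4H-chromen-3-yl hydrogen sulfate F4.
  - The filtrate is hydrogenolysed directly over dry Pd/C, with toluene as the only by-product.
  - Filtration under argon and cold evaporation follow.
- **Return:** The route is rejoined at 18.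

Third, step 7.
- **Risk:** Attack of fluoride at silicon may be slow for an ether linkage. The basic fluoride medium may instead add at C2 and open ring C.
- **Fallback:** This replaces nucleophilic attack at silicon by electrophilic activation of the ether. It sets out from 13. CF3CO2H in CH2Cl2 at 0 °C protonates O3 (assisted by the C4 carbonyl), and the β-silyl group drives loss of ethene and of the silyl group as its trifluoroacetate. The contact time is kept short so that the aryl benzyl ethers are spared. This fallback makes no new compound (F0).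
- **Return:** The route is rejoined at 14.

**Further compounds**
F1 | step 6 | 3,4,5-tris(benzyloxy)-2-[(triphenyl-λ5-phosphanylidene)acetyl]phenyl 4-(benzyloxy)benzoate | O=C(C=P(c1ccccc1)(c1ccccc1)c1ccccc1)c1c(OC(=O)c2ccc(OCc3ccccc3)cc2)cc(OCc2ccccc2)c(OCc2ccccc2)c1OCc1ccccc1
F2 | step 6 | 5,6,7-tris(benzyloxy)-2-[4-(benzyloxy)phenyl]-4H-chromen-4-one | O=c1cc(-c2ccc(OCc3ccccc3)cc2)oc2cc(OCc3ccccc3)c(OCc3ccccc3)c(OCc3ccccc3)c12
F3 | step 6 | 2,3-epoxide of F2 (racemic 2,3-epoxyflavanone, oxirane cis-fused to ring C; one enantiomer drawn) | O=C1c2c(OCc3ccccc3)c(OCc3ccccc3)c(OCc3ccccc3)cc2O[C@@]2(c3ccc(OCc4ccccc4)cc3)O[C@@H]12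
F4 | step 10 | 5,6,7-tris(benzyloxy)-2-[4-(benzyloxy)phenyl]-4-oxo-4H-chromen-3-yl hydrogen sulfate | O=c1c(OS(=O)(=O)O)c(-c2ccc(OCc3ccccc3)cc2)oc2cc(OCc3ccccc3)c(OCc3ccccc3)c(OCc3ccccc3)c12
F0 | step 7 | none | none
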